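Remark on the chemistry: the target has no stereocentre, so every selectivity question is one of constitution; 7 and 10 are taken as purchasable benzyl ethers.

## The problem

The target (C24H18O14) is a linear chain of four oxygenated benzene rings held by three diaryl ether oxygens: ring A (2,4,6-trihydroxyphenyl), ring B (a 1,2,3,5-tetraoxygenated ring with two free hydroxyls), ring C (a benzene-1,3,5-triol with aryloxy groups on C2 and C4) and ring D (3,4,5-trihydroxyphenyl). Ring C is the core of the difficulty: every carbon but one carries oxygen, and each of its two ether carbons lies between two hydroxyl-bearing carbons, so a coupling approach must form two diaryl ether bonds at doubly ortho-substituted, electron-rich positions of the same ring. The ether carbon of ring A is flanked in the same way, whereas rings B and D meet their ether oxygens at unhindered positions. Ring B needs its four oxygens told apart: two stay free, the one para to the central oxygen goes to ring A and the remaining one to ring C. The eleven free phenols (the vicinal triol of ring D, the vicinal diol of ring B, two phloroglucinol-type rings) do not survive oxidants, electrophiles or air in the presence of base, so they must be set free last under neutral, non-oxidising conditions. The feature that opens a way round the hindered couplings is the pattern of ring C itself: hydroxyls on C1, C3 and C5, aryloxy groups on C2 and C4, hydrogen on C6. This makes ring C the trienol tautomer of a 2,4-bis(aryloxy)cyclohexane-1,3,5-trione, that is, the Claisen ring-closure product of a 3,5-dioxohexanoate chain bearing the aryloxy groups on its C4 and C6. In that open chain each ether carbon of ring C is an sp3 carbon next to a carbonyl group, where an aryl ether is made by simple substitution.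

## Retrosynthesis

**18 from 17.** The six benzyl–oxygen bonds on rings A and D and the two ketal C–O bonds on ring B are cut together. Benzyl ethers and a diphenylmethylene ketal are chosen over methyl ethers because one hydrogenolysis removes all of them without acid, base or oxidant. Triol 17 already carries the three hydroxyls of ring C free, so only eight oxygens need a protecting group. The forward step must leave the three diaryl ethers intact.

**17 from 16 (key cut).** The C1–C2 bond of ring C is cut in a retro-Claisen sense, which opens the ring to the 3,5-dioxohexanoate 16. This is preferred to cutting the two aryl–oxygen bonds of ring C because it turns both hindered diaryl ethers into α-aryloxy carbonyl units and removes any need to protect ring C. Precursor 16 is an open chain with no pentaoxygenated arene. The forward reaction must close the ring through carbon (C6 of the chain onto the ester carbon C1), not through the enol oxygen.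

**16 from 9 and 14.** The C4–C5 bond of the chain is cut, giving the β-keto ester 14 (as its dianion 15) and the aryloxyacetate 9. This cut places the one intermolecular C–C bond formation under kinetic control with the most nucleophilic carbon available. It also splits the chain into a ring D piece and a ring A–B piece of similar weight. The ring D piece is made the dianion because that partner is used in excess and 14 is the cheaper one.

**14 from 12 and 13; 12 from 10.** The alkyl C–O bond next to the ketone is cut (substitution of chloride in 13 by phenol 12). Phenol 12 comes from aldehyde 10 by exchange of the formyl group for a hydroxyl. Both are standard operations on unhindered positions.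

**9 from 6 and 8; 8 from 7.** The ring A–oxygen bond is cut. This is the only diaryl ether made by coupling, and only its ring A side is hindered. Building ring A by the same ring construction as ring C was set aside because ring B would then need two differently addressed acetate arms. The forward Ullmann coupling must tolerate a methyl ester and a ketal.

**6 from 4, 4 from 2 and 3, 2 from 1.** The ring B oxygens are differentiated without any selective protection. In symmetric 1 either vicinal pair of hydroxyls gives the same ketal 2, leaving one free hydroxyl. That hydroxyl is alkylated with 3 and so receives the two carbons that become C2 and C3 of ring C. The fourth oxygen is then created from the formyl group (4 to 6).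

## Roads not taken

**Alternative 1:** the obvious plan cuts the two aryl–oxygen bonds at C2 and C4 of ring C. The forward key steps are two successive Ullmann couplings of 1,3,5-tris(benzyloxy)-2,4-dibromobenzene A1, first with phenol 12 and then with the ring A–B phenol 2,2-diphenyl-6-[2,4,6-tris(benzyloxy)phenoxy]-1,3-benzodioxol-4-ol A2. Each coupling must take place at a C–Br bond flanked by two benzyloxy groups on a very electron-rich ring, where activation by monovalent copper is slow and hydrodehalogenation competes. The first coupling on the symmetric dihalide is statistical. Ring C needs three more benzyl groups, and A2 needs a temporary protecting group on ring B. The chosen plan avoids both hindered couplings and is several steps shorter.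

**Alternative 2:** both C–C bonds next to the hydrogen-bearing carbon of ring C are cut. The forward step is a one-pot double C-acylation of the ketone 1-({2,2-diphenyl-6-[2,4,6-tris(benzyloxy)phenoxy]-1,3-benzodioxol-4-yl}oxy)-3-[3,4,5-tris(benzyloxy)phenoxy]propan-2-one A3 with malonyl dichloride. Here both bonds must be formed by weakly activated α-aryloxy carbons in a medium without alkoxide, where the acyl chloride formed after the first acylation is captured irreversibly by the enol oxygen. The HCl set free endangers the ketal and promotes cyclodehydration of the α-aryloxy ketone onto its electron-rich ring. Base-mediated variants stall because a malonate is more acidic than the ketone. The chosen plan forms the first bond with a dianion and leaves one ring closure to a methoxide medium in which O-acylation is reversible.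

**Alternative 3:** the ring D–oxygen and ring B–oxygen bonds are cut on the side of rings D and B. The forward step is addition of a hindered ring C phenoxide, from 2,4,6-tris(benzyloxy)-3-(methoxymethoxy)phenol A5, to the aryne generated with fluoride from 3,4,5-tris(benzyloxy)-2-(trimethylsilyl)phenyl trifluoromethanesulfonate A4, followed by a second such addition after unmasking. Hindered phenoxides add well to arynes, but each aryne precursor needs several steps. A5 must carry five differentiated oxygens, and the regiochemistry of addition to the ring B aryne, which bears an aryloxy group and a ketal, is less secure. Ring C stays fully protected throughout and the step count is higher than in the chosen plan.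

Key step: step 9

## Route

Step 1
Reactants: 1 3,4,5-trihydroxybenzaldehyde
Product: 2 7-hydroxy-2,2-diphenyl-1,3-benzodioxole-5-carbaldehyde
Conditions: Ph2CCl2, K2CO3, MeCN, rt, argon
Reagents that add atoms: dichlorodiphenylmethane, ClC(Cl)(c1ccccc1)c1ccccc1
Why: Ketal formation from a catechol and a gem-dichloride (double substitution); 1 is symmetric about its C1–C4 axis, so closure over either vicinal pair of hydroxyls gives the same benzodioxole and leaves exactly one free hydroxyl. The ketal is later removed by the same hydrogenolysis as the benzyl ethers.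

Step 2
Reactants: 2 7-hydroxy-2,2-diphenyl-1,3-benzodioxole-5-carbaldehyde; 3 methyl bromoacetate
Product: 4 methyl 2-[(6-formyl-2,2-diphenyl-1,3-benzodioxol-4-yl)oxy]acetate
Conditions: K2CO3, acetone, 50 °C
Reagents that add atoms: none
Why: Williamson ether synthesis on the only free phenol with an activated primary bromide; the CH2 and the ester carbon of 3 become C2 and C3 of ring C.

Step 3
Reactants: 4 methyl 2-[(6-formyl-2,2-diphenyl-1,3-benzodioxol-4-yl)oxy]acetate
Product: 6 methyl 2-[(6-hydroxy-2,2-diphenyl-1,3-benzodioxol-4-yl)oxy]acetate, via aryl formate 5 (not isolated)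
Conditions: mCPBA, CH2Cl2, 0 °C to rt; then K2CO3 (cat.), MeOH, 0 °C
Reagents that add atoms: mCPBA, OOC(=O)c1cccc(Cl)c1
Why: Baeyer–Villiger oxidation of an aldehyde whose ring carries an oxygen para to the formyl group, so aryl migration should outrun hydride migration (the piperonal-to-sesamol case); the formate is cleaved by methanolysis, which cannot scramble the methyl ester.

Step 4
Reactants: 7 1,3,5-tris(benzyloxy)benzene
Product: 8 1,3,5-tris(benzyloxy)-2-iodobenzene
Conditions: N-iodosuccinimide (1.0 equiv), MeCN, 0 °C to rt, dark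
Reagents that add atoms: N-iodosuccinimide, O=C1CCC(=O)N1I
Why: Electrophilic aromatic iodination of a phloroglucinol triether; the three free ring positions are equivalent and one equivalent of reagent should stop at the monoiodide.

Step 5
Reactants: 6 methyl 2-[(6-hydroxy-2,2-diphenyl-1,3-benzodioxol-4-yl)oxy]acetate; 8 1,3,5-tris(benzyloxy)-2-iodobenzene
Product: 9 methyl 2-({2,2-diphenyl-6-[2,4,6-tris(benzyloxy)phenoxy]-1,3-benzodioxol-4-yl}oxy)acetate
Conditions: CuI (cat.), picolinic acid (cat.), K3PO4, DMSO, 90 °C, argon
Reagents that add atoms: none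
Why: Ullmann diaryl ether synthesis; the phenol is unhindered and electron-rich, all hindrance lies on the iodide, and this ligand system is known to tolerate ortho-substituted partners and esters.

Step 6
Reactants: 10 3,4,5-tris(benzyloxy)benzaldehyde
Product: 12 3,4,5-tris(benzyloxy)phenol, via 3,4,5-tris(benzyloxy)phenyl formate 11 (not isolated)
Conditions: mCPBA, CH2Cl2, 0 °C to rt; then K2CO3 (cat.), MeOH, 0 °C
Reagents that add atoms: mCPBA, OOC(=O)c1cccc(Cl)c1
Why: Baeyer–Villiger oxidation of a para-alkoxybenzaldehyde followed by formate methanolysis, the standard entry to 3,4,5-trialkoxyphenols.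

Step 7
Reactants: 12 3,4,5-tris(benzyloxy)phenol; 13 methyl 4-chloro-3-oxobutanoate
Product: 14 methyl 3-oxo-4-[3,4,5-tris(benzyloxy)phenoxy]butanoate
Conditions: NaH (2.2 equiv), THF, 0 to 45 °C; then dilute HCl
Reagents that add atoms: none
Why: Williamson ether synthesis; with two equivalents of NaH the chloro keto ester is held as its sodium enolate, which suppresses self-condensation, while the phenoxide displaces the primary chloride next to the carbonyl group.

Step 8
Reactants: 14 methyl 3-oxo-4-[3,4,5-tris(benzyloxy)phenoxy]butanoate; 9 methyl 2-({2,2-diphenyl-6-[2,4,6-tris(benzyloxy)phenoxy]-1,3-benzodioxol-4-yl}oxy)acetate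
Product: 16 methyl 6-({2,2-diphenyl-6-[2,4,6-tris(benzyloxy)phenoxy]-1,3-benzodioxol-4-yl}oxy)-3,5-dioxo-4-[3,4,5-tris(benzyloxy)phenoxy]hexanoate (racemic at C4; largely enolised), via dilithium 1-methoxy-4-aryloxybuta-1,3-diene-1,3-diolate 15 (not isolated)
Conditions: 14 (2.2 equiv), LiN(i-Pr)2 (4.5 equiv), THF, −78 to 0 °C; then 9, −78 to −20 °C; AcOH quench
Reagents that add atoms: none
Why: Claisen acylation of a β-keto ester dianion at its γ-carbon, the carbon that bears the ring D oxygen, by an α-aryloxy ester, which is an activated and unhindered acyl donor. The product is deprotonated at once by the second equivalent of dianion, which should prevent a second addition; the stereocentre at C4 is of no consequence because it is lost on aromatisation.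

Step 9
Reactants: 16 methyl 6-({2,2-diphenyl-6-[2,4,6-tris(benzyloxy)phenoxy]-1,3-benzodioxol-4-yl}oxy)-3,5-dioxo-4-[3,4,5-tris(benzyloxy)phenoxy]hexanoate
Product: 17 2-({2,2-diphenyl-6-[2,4,6-tris(benzyloxy)phenoxy]-1,3-benzodioxol-4-yl}oxy)-4-[3,4,5-tris(benzyloxy)phenoxy]benzene-1,3,5-triol
Conditions: NaOMe (6 equiv), MeOH–THF, 65 °C, argon; then 1 M HCl, 0 °C
Reagents that add atoms: none
Why: Methoxide deprotonates 16 at C2 and C4 (hexanoate numbering) and, in equilibrium, at C6, the aryloxy-bearing methylene next to the C5 ketone; this carbanion attacks the C1 ester carbonyl, methoxide leaves, and the resulting 2,4-bis(aryloxy)cyclohexane-1,3,5-trione tautomerises at once to the phenoxide of 17, so that aromatisation makes the closure irreversible. The closest known reaction type is the Claisen (Dieckmann-type) cyclisation by which 3,5-dioxoalkanoates and 3,5,7-trioxoalkanoates are closed to phloroglucinols, the laboratory counterpart of the polyketide ring closure that gives phloroglucinol itself. Ring C closes in the 6-(enolexo)-exo-trig mode, and it is the only six-membered carbocycle the chain can form, since attack of the C2 or C4 carbanion on any carbonyl would give a four-membered ring and no aldol closure is possible. No stereocentre is created and the one at C4 of 16 disappears. The step needs C-acylation to win over O-acylation by the C5 enolate oxygen and over retro-Claisen cleavage: the lactone from O-acylation is an enol ester that methoxide should reopen, the 1,3-diketone is shielded as its enolate, and the aryloxy group on C6 acidifies the closing carbon, so the equilibrating mixture should drain into the aromatic product. The constitution of ring C follows from the chain alone: the ring D oxygen sits on C4 and the ring B oxygen on C6, the two carbons that flank C5.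

Step 10
Reactants: 17 2-({2,2-diphenyl-6-[2,4,6-tris(benzyloxy)phenoxy]-1,3-benzodioxol-4-yl}oxy)-4-[3,4,5-tris(benzyloxy)phenoxy]benzene-1,3,5-triol
Product: 18 2-[2,3-dihydroxy-5-(2,4,6-trihydroxyphenoxy)phenoxy]-4-(3,4,5-trihydroxyphenoxy)benzene-1,3,5-triol
Conditions: H2 (1 atm), Pd(OH)2/C, THF–MeOH (degassed), rt; filtration and concentration under argon
Reagents that add atoms: none
Why: Hydrogenolysis of six benzyl aryl ethers and of the diphenylmethylene ketal over palladium; diaryl ethers and free phenols are inert under these conditions, and the air-sensitive polyphenol is released only in the last, neutral and reductive step.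

## Compound list

1 | 3,4,5-trihydroxybenzaldehyde | O=Cc1cc(O)c(O)c(O)c1 | starting material
2 | 7-hydroxy-2,2-diphenyl-1,3-benzodioxole-5-carbaldehyde | O=Cc1cc(O)c2OC(c3ccccc3)(c3ccccc3)Oc2c1 | intermediate
3 | methyl bromoacetate | COC(=O)CBr | starting material
4 | methyl 2-[(6-formyl-2,2-diphenyl-1,3-benzodioxol-4-yl)oxy]acetate | COC(=O)COc1cc(C=O)cc2OC(c3ccccc3)(c3ccccc3)Oc12 | intermediate
5 | methyl 2-{[6-(formyloxy)-2,2-diphenyl-1,3-benzodioxol-4-yl]oxy}acetate | COC(=O)COc1cc(OC=O)cc2OC(c3ccccc3)(c3ccccc3)Oc12 | intermediate
6 | methyl 2-[(6-hydroxy-2,2-diphenyl-1,3-benzodioxol-4-yl)oxy]acetate | COC(=O)COc1cc(O)cc2OC(c3ccccc3)(c3ccccc3)Oc12 | intermediate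
7 | 1,3,5-tris(benzyloxy)benzene | c1ccc(COc2cc(OCc3ccccc3)cc(OCc3ccccc3)c2)cc1 | starting material
8 | 1,3,5-tris(benzyloxy)-2-iodobenzene | Ic1c(OCc2ccccc2)cc(OCc2ccccc2)cc1OCc1ccccc1 | intermediate
9 | methyl 2-({2,2-diphenyl-6-[2,4,6-tris(benzyloxy)phenoxy]-1,3-benzodioxol-4-yl}oxy)acetate | COC(=O)COc1cc(Oc2c(OCc3ccccc3)cc(OCc3ccccc3)cc2OCc2ccccc2)cc2OC(c3ccccc3)(c3ccccc3)Oc12 | intermediate
10 | 3,4,5-tris(benzyloxy)benzaldehyde | O=Cc1cc(OCc2ccccc2)c(OCc2ccccc2)c(OCc2ccccc2)c1 | starting material
11 | 3,4,5-tris(benzyloxy)phenyl formate | O=COc1cc(OCc2ccccc2)c(OCc2ccccc2)c(OCc2ccccc2)c1 | intermediate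
12 | 3,4,5-tris(benzyloxy)phenol | Oc1cc(OCc2ccccc2)c(OCc2ccccc2)c(OCc2ccccc2)c1 | intermediate
13 | methyl 4-chloro-3-oxobutanoate | COC(=O)CC(=O)CCl | starting material
14 | methyl 3-oxo-4-[3,4,5-tris(benzyloxy)phenoxy]butanoate | COC(=O)CC(=O)COc1cc(OCc2ccccc2)c(OCc2ccccc2)c(OCc2ccccc2)c1 | intermediate
15 | dilithium 1-methoxy-4-[3,4,5-tris(benzyloxy)phenoxy]buta-1,3-diene-1,3-diolate | [Li+].[Li+].COC([O-])=CC([O-])=COc1cc(OCc2ccccc2)c(OCc2ccccc2)c(OCc2ccccc2)c1 | intermediate
16 | methyl 6-({2,2-diphenyl-6-[2,4,6-tris(benzyloxy)phenoxy]-1,3-benzodioxol-4-yl}oxy)-3,5-dioxo-4-[3,4,5-tris(benzyloxy)phenoxy]hexanoate (racemic) | COC(=O)CC(=O)C(Oc1cc(OCc2ccccc2)c(OCc2ccccc2)c(OCc2ccccc2)c1)C(=O)COc1cc(Oc2c(OCc3ccccc3)cc(OCc3ccccc3)cc2OCc2ccccc2)cc2OC(c3ccccc3)(c3ccccc3)Oc12 | intermediate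
17 | 2-({2,2-diphenyl-6-[2,4,6-tris(benzyloxy)phenoxy]-1,3-benzodioxol-4-yl}oxy)-4-[3,4,5-tris(benzyloxy)phenoxy]benzene-1,3,5-triol | Oc1cc(O)c(Oc2cc(OCc3ccccc3)c(OCc3ccccc3)c(OCc3ccccc3)c2)c(O)c1Oc1cc(Oc2c(OCc3ccccc3)cc(OCc3ccccc3)cc2OCc2ccccc2)cc2OC(c3ccccc3)(c3ccccc3)Oc12 | intermediate
18 | 2-[2,3-dihydroxy-5-(2,4,6-trihydroxyphenoxy)phenoxy]-4-(3,4,5-trihydroxyphenoxy)benzene-1,3,5-triol | Oc1cc(O)c(Oc2cc(O)c(O)c(Oc3c(O)cc(O)c(Oc4cc(O)c(O)c(O)c4)c3O)c2)c(O)c1 | target

## Step count and risk

Total step count: 10. Longest linear sequence: 7 steps (steps 1, 2, 3, 5, 8, 9, 10).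

**Step 9 (key step).** The most likely failure is ring closure through the enolate oxygen at C5 (lactonisation) or methoxide-induced retro-Claisen cleavage of the diketone outrunning the C-acylation. The closing carbon is activated by only one carbonyl group, and the ester is deactivated whenever the neighbouring β-keto ester is deprotonated. The fallback gives up the ring construction and takes ring C from a preformed arene by known Ullmann chemistry. It sets out from 7, which two equivalents of N-iodosuccinimide should convert into 1,3,5-tris(benzyloxy)-2,4-diiodobenzene F1. Copper-catalysed coupling (CuI, picolinic acid, K3PO4) of an excess of F1 with phenol 12 should give 1,3,5-tris(benzyloxy)-2-iodo-4-[3,4,5-tris(benzyloxy)phenoxy]benzene F2. A second coupling with the free hydroxyl of aldehyde 2 should give 2,2-diphenyl-7-{2,4,6-tris(benzyloxy)-3-[3,4,5-tris(benzyloxy)phenoxy]phenoxy}-1,3-benzodioxole-5-carbaldehyde F3. Baeyer–Villiger oxidation with mCPBA should give 2,2-diphenyl-7-{2,4,6-tris(benzyloxy)-3-[3,4,5-tris(benzyloxy)phenoxy]phenoxy}-1,3-benzodioxol-5-yl formate F4, and methanolysis the phenol 2,2-diphenyl-7-{2,4,6-tris(benzyloxy)-3-[3,4,5-tris(benzyloxy)phenoxy]phenoxy}-1,3-benzodioxol-5-ol F5. A last coupling with iodide 8 should give 2,2-diphenyl-4-{2,4,6-tris(benzyloxy)-3-[3,4,5-tris(benzyloxy)phenoxy]phenoxy}-6-[2,4,6-tris(benzyloxy)phenoxy]-1,3-benzodioxole F6. Hydrogenolysis of F6 under the conditions of step 10 should return the route at 18.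

**Step 8.** The most likely failure is proton transfer from the α-aryloxy ester to the dianion (enolisation of the electrophile) in place of acylation, which returns both partners. The fallback replaces the Claisen acylation by an aldol addition followed by oxidation. It sets out from 9, which i-Bu2AlH at −78 °C should reduce to 2-({2,2-diphenyl-6-[2,4,6-tris(benzyloxy)phenoxy]-1,3-benzodioxol-4-yl}oxy)acetaldehyde F7. Addition of dianion 15 (from 14) to F7 should give methyl 6-({2,2-diphenyl-6-[2,4,6-tris(benzyloxy)phenoxy]-1,3-benzodioxol-4-yl}oxy)-5-hydroxy-3-oxo-4-[3,4,5-tris(benzyloxy)phenoxy]hexanoate F8 as a mixture of diastereomers. Oxidation of F8 with Dess–Martin periodinane should return the route at 16.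

**Step 5.** The most likely failure is slow activation of the doubly ortho-substituted, electron-rich C–I bond, leading to hydrodeiodination of 8 and recovery of the phenol. The fallback reverses the polarity of the coupling and changes the metal. It sets out from 6, which Tf2O and pyridine should convert into methyl 2-[(2,2-diphenyl-6-{[(trifluoromethyl)sulfonyl]oxy}-1,3-benzodioxol-4-yl)oxy]acetate F9, and from 8, which palladium-catalysed hydroxylation (Pd2(dba)3, t-BuXPhos, KOH, dioxane–water) should convert into 2,4,6-tris(benzyloxy)phenol F10. Palladium-catalysed C–O coupling of F9 with F10 (Pd(OAc)2, t-BuXPhos, K3PO4, toluene, 100 °C) places the hindered ring on the nucleophile and should return the route at 9.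

**Step 10.** The most likely failure is oxidative degradation of the vicinal triol and diol rings during isolation, or incomplete cleavage of the ketal, which would leave mixtures that cannot be purified as free phenols. The fallback isolates the product in protected form. It sets out from 17: after hydrogenolysis as in step 10 the crude product is acetylated at once (Ac2O, pyridine) to the undecaacetate of 18, F11, which is stable to air and can be purified on silica. Acid-catalysed methanolysis of F11 (HCl in degassed MeOH, argon) should return the route at 18.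

## Further compounds

F1 | step 9 | 1,3,5-tris(benzyloxy)-2,4-diiodobenzene | Ic1c(OCc2ccccc2)cc(OCc2ccccc2)c(I)c1OCc1ccccc1
F2 | step 9 | 1,3,5-tris(benzyloxy)-2-iodo-4-[3,4,5-tris(benzyloxy)phenoxy]benzene | Ic1c(OCc2ccccc2)cc(OCc2ccccc2)c(Oc2cc(OCc3ccccc3)c(OCc3ccccc3)c(OCc3ccccc3)c2)c1OCc1ccccc1
F3 | step 9 | 2,2-diphenyl-7-{2,4,6-tris(benzyloxy)-3-[3,4,5-tris(benzyloxy)phenoxy]phenoxy}-1,3-benzodioxole-5-carbaldehyde | O=Cc1cc(Oc2c(OCc3ccccc3)cc(OCc3ccccc3)c(Oc3cc(OCc4ccccc4)c(OCc4ccccc4)c(OCc4ccccc4)c3)c2OCc2ccccc2)c2OC(c3ccccc3)(c3ccccc3)Oc2c1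
F4 | step 9 | 2,2-diphenyl-7-{2,4,6-tris(benzyloxy)-3-[3,4,5-tris(benzyloxy)phenoxy]phenoxy}-1,3-benzodioxol-5-yl formate | O=COc1cc(Oc2c(OCc3ccccc3)cc(OCc3ccccc3)c(Oc3cc(OCc4ccccc4)c(OCc4ccccc4)c(OCc4ccccc4)c3)c2OCc2ccccc2)c2OC(c3ccccc3)(c3ccccc3)Oc2c1
F5 | step 9 | 2,2-diphenyl-7-{2,4,6-tris(benzyloxy)-3-[3,4,5-tris(benzyloxy)phenoxy]phenoxy}-1,3-benzodioxol-5-ol | Oc1cc(Oc2c(OCc3ccccc3)cc(OCc3ccccc3)c(Oc3cc(OCc4ccccc4)c(OCc4ccccc4)c(OCc4ccccc4)c3)c2OCc2ccccc2)c2OC(c3ccccc3)(c3ccccc3)Oc2c1
F6 | step 9 | 2,2-diphenyl-4-{2,4,6-tris(benzyloxy)-3-[3,4,5-tris(benzyloxy)phenoxy]phenoxy}-6-[2,4,6-tris(benzyloxy)phenoxy]-1,3-benzodioxole | c1(Oc2c(OCc3ccccc3)cc(OCc3ccccc3)cc2OCc2ccccc2)cc(Oc2c(OCc3ccccc3)cc(OCc3ccccc3)c(Oc3cc(OCc4ccccc4)c(OCc4ccccc4)c(OCc4ccccc4)c3)c2OCc2ccccc2)c2OC(c3ccccc3)(c3ccccc3)Oc2c1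
F7 | step 8 | 2-({2,2-diphenyl-6-[2,4,6-tris(benzyloxy)phenoxy]-1,3-benzodioxol-4-yl}oxy)acetaldehyde | O=CCOc1cc(Oc2c(OCc3ccccc3)cc(OCc3ccccc3)cc2OCc2ccccc2)cc2OC(c3ccccc3)(c3ccccc3)Oc12
F8 | step 8 | methyl 6-({2,2-diphenyl-6-[2,4,6-tris(benzyloxy)phenoxy]-1,3-benzodioxol-4-yl}oxy)-5-hydroxy-3-oxo-4-[3,4,5-tris(benzyloxy)phenoxy]hexanoate (mixture of diastereomers) | COC(=O)CC(=O)C(Oc1cc(OCc2ccccc2)c(OCc2ccccc2)c(OCc2ccccc2)c1)C(O)COc1cc(Oc2c(OCc3ccccc3)cc(OCc3ccccc3)cc2OCc2ccccc2)cc2OC(c3ccccc3)(c3ccccc3)Oc12
F9 | step 5 | methyl 2-[(2,2-diphenyl-6-{[(trifluoromethyl)sulfonyl]oxy}-1,3-benzodioxol-4-yl)oxy]acetate | COC(=O)COc1cc(OS(=O)(=O)C(F)(F)F)cc2OC(c3ccccc3)(c3ccccc3)Oc12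
F10 | step 5 | 2,4,6-tris(benzyloxy)phenol | Oc1c(OCc2ccccc2)cc(OCc2ccccc2)cc1OCc1ccccc1
F11 | step 10 | undecaacetate of 18 | CC(=O)Oc1cc(OC(C)=O)c(Oc2cc(OC(C)=O)c(OC(C)=O)c(Oc3c(OC(C)=O)cc(OC(C)=O)c(Oc4cc(OC(C)=O)c(OC(C)=O)c(OC(C)=O)c4)c3OC(C)=O)c2)c(OC(C)=O)c1
A1 | alternative 1 | 1,3,5-tris(benzyloxy)-2,4-dibromobenzene | Brc1c(OCc2ccccc2)cc(OCc2ccccc2)c(Br)c1OCc1ccccc1
A2 | alternative 1 | 2,2-diphenyl-6-[2,4,6-tris(benzyloxy)phenoxy]-1,3-benzodioxol-4-ol | Oc1cc(Oc2c(OCc3ccccc3)cc(OCc3ccccc3)cc2OCc2ccccc2)cc2OC(c3ccccc3)(c3ccccc3)Oc12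
A3 | alternative 2 | 1-({2,2-diphenyl-6-[2,4,6-tris(benzyloxy)phenoxy]-1,3-benzodioxol-4-yl}oxy)-3-[3,4,5-tris(benzyloxy)phenoxy]propan-2-one | O=C(COc1cc(OCc2ccccc2)c(OCc2ccccc2)c(OCc2ccccc2)c1)COc1cc(Oc2c(OCc3ccccc3)cc(OCc3ccccc3)cc2OCc2ccccc2)cc2OC(c3ccccc3)(c3ccccc3)Oc12
A4 | alternative 3 | 3,4,5-tris(benzyloxy)-2-(trimethylsilyl)phenyl trifluoromethanesulfonate | C[Si](C)(C)c1c(OS(=O)(=O)C(F)(F)F)cc(OCc2ccccc2)c(OCc2ccccc2)c1OCc1ccccc1
A5 | alternative 3 | 2,4,6-tris(benzyloxy)-3-(methoxymethoxy)phenol | Oc1c(OCc2ccccc2)cc(OCc2ccccc2)c(OCOC)c1OCc1ccccc1
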